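**Retrosynthetic overview**
1. The target is a (3Z,4S)-3-arylidene-4-benzyloxolan-2-one. The last operations are a global desilylation and, before it, a Z-selective Horner–Wadsworth–Emmons union of an α-phosphono lactone with silylated 3,4-dihydroxy-5-methoxybenzaldehyde (C3=CH bond).
2. The oxolan-2-one is the only ring to be built. It is cut at C3–C4 and C5–O1 at once, giving an acyclic (Z)-3-arylprop-1-enyl p-tolyl sulfoxide (C4, C5 and the benzyl arm) and dichloroketene (C2, C3).
3. Enabling feature: in the lactone ring C2 (C=O) and C5 (OCH2) stand 1,4, so C3 and C4 are both donor-type carbons and need polarity reversal to be joined. C5 is an unsubstituted CH2 and C3 an sp2 carbon without hydrogen. C5 can therefore carry a temporary sulfur, whose sulfonium and thionium forms make C4 and C5 acceptors and whose stereocentre controls C4, and C3 can carry two temporary chlorines.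
4. Both temporary groups leave in one radical reduction. The sulfoxide is assembled from an aryl Grignard reagent, methoxyallene and menthyl p-toluenesulfinate, followed by cis-hydrogenation.
5. Ring order: both arenes are purchased, the lactone ring forms in the key step, and no other ring is made.

Key step: step 5

Remark: the bond descriptors of the SMILES place the 3,4-dihydroxy-5-methoxyphenyl ring cis to the lactone C=O, so the route aims at the (3Z,4S) isomer.

**Route**

Step 1
Reactants: 1 4-bromo-2-methoxyphenol
Product: 2 (4-bromo-2-methoxyphenoxy)(tert-butyl)dimethylsilane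
Conditions: TBSCl, imidazole, DMF, rt
Reagents that add atoms: tert-butyldimethylsilyl chloride, CC(C)(C)[Si](C)(C)Cl
Why: Imidazole-promoted silyl ether formation masks the acidic phenol before the organomagnesium steps and gives a group that can later be removed without base or hydrogenation; no stereocentre is involved.

Step 2
Reactants: 2 (4-bromo-2-methoxyphenoxy)(tert-butyl)dimethylsilane; 3 methoxyallene (1-methoxypropa-1,2-diene)
Product: 5 tert-butyl[2-methoxy-4-(prop-2-yn-1-yl)phenoxy]dimethylsilane, via arylmagnesium bromide 4 (not isolated)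
Conditions: Mg, THF, 65 °C; then CuBr (cat.), 3, THF, −10 °C to rt
Reagents that add atoms: none
Why: Grignard formation followed by copper-catalysed SN2′ displacement of methoxide from methoxyallene is a known direct route to 3-arylprop-1-ynes and avoids the allene/alkyne mixtures that propargyl halides give.

Step 3
Reactants: 5 tert-butyl[2-methoxy-4-(prop-2-yn-1-yl)phenoxy]dimethylsilane; 6 (1S,2R,5S)-menthyl (R)-4-methylbenzenesulfinate
Product: 8 tert-butyl(2-methoxy-4-{3-[(R)-(4-methylphenyl)sulfinyl]prop-2-yn-1-yl}phenoxy)dimethylsilane, via alkynylmagnesium bromide 7 (not isolated)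
Conditions: EtMgBr, THF, 0 °C to rt; then added to 6, toluene, −20 °C; neutral work-up
Reagents that add atoms: none
Why: In the Andersen sulfoxide synthesis the alkynyl Grignard reagent displaces menthoxide from the diastereomerically pure sulfinate with inversion at sulfur, which sets the sulfur stereocentre (descriptor R because the substituted alkynyl group outranks p-tolyl).

Step 4
Reactants: 8 tert-butyl(2-methoxy-4-{3-[(R)-(4-methylphenyl)sulfinyl]prop-2-yn-1-yl}phenoxy)dimethylsilane
Product: 9 tert-butyl(2-methoxy-4-{(2Z)-3-[(S)-(4-methylphenyl)sulfinyl]prop-2-en-1-yl}phenoxy)dimethylsilane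
Conditions: H2 (1 atm), RhCl(PPh3)3 (cat.), toluene, rt
Reagents that add atoms: none
Why: Homogeneous syn-hydrogenation of a 1-alkynyl sulfoxide is a known route to (Z)-1-alkenyl sulfoxides; the Z geometry follows from cis delivery of H2, and sulfur keeps its arrangement in space (descriptor now S because p-tolyl outranks alkenyl).

Step 5
Reactants: 9 tert-butyl(2-methoxy-4-{(2Z)-3-[(S)-(4-methylphenyl)sulfinyl]prop-2-en-1-yl}phenoxy)dimethylsilane; 10 trichloroacetyl chloride
Product: 14 (4R,5S)-4-{[4-(tert-butyldimethylsilyloxy)-3-methoxyphenyl]methyl}-3,3-dichloro-5-[(4-methylphenyl)sulfanyl]oxolan-2-one, via dichloroketene 11 (not isolated), via acyloxysulfonium enolate 12 (not isolated), via thionium carboxylate 13 (not isolated)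
Conditions: Zn–Cu couple, Et2O, 35 °C, slow addition of 10
Reagents that add atoms: none
Why: Zinc dechlorinates 10 to dichloroketene 11, whose carbonyl carbon is attacked by the sulfinyl oxygen of 9 to give zwitterion 12; its C=C–S–O–C=C array undergoes a charge-accelerated [3,3]-sigmatropic shift that breaks S–O and joins the CCl2 carbon to the benzyl-bearing alkene carbon, and the carboxylate of the resulting thionium ion 13 collapses on the sulfur-bearing carbon, so C3–C4 and C5–O1 of the oxolanone arise in one operation. This is the vinyl sulfoxide–dichloroketene lactonisation (Marino lactonisation), an additive Pummerer process with close precedent on 2-alkyl- and 2-arylmethyl-substituted alkenyl p-tolyl sulfoxides. The single ring closes by 5-exo-trig attack of carboxylate oxygen on the C=S+ carbon, faster than rotation about C4–C5. C4 is set by sulfur-to-carbon chirality transfer: in the reactive rotamer the sulfur lone pair lies inside and eclipses the Z-substituted alkene (least A1,3 strain), p-tolyl points outward, and the enolate carbon is delivered suprafacially to the alkene face that carries the S–O bond, which for the (S)-sulfoxide and the Z alkene should give the required configuration; C5 follows from net syn addition to the Z alkene (arylthio cis to benzyl) and is erased in step 6. The step needs O-acylation to outrun [2+2] cycloaddition and needs the arene and the silyl ether to stay untouched; the sulfinyl oxygen is by far the best nucleophile for the strongly electrophilic ketene, the alkene is electron-poor, and the ion pair in 13 collapses intramolecularly before the arene can intercept it.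

Step 6
Reactants: 14 (4R,5S)-4-{[4-(tert-butyldimethylsilyloxy)-3-methoxyphenyl]methyl}-3,3-dichloro-5-[(4-methylphenyl)sulfanyl]oxolan-2-one
Product: 15 (4S)-4-{[4-(tert-butyldimethylsilyloxy)-3-methoxyphenyl]methyl}oxolan-2-one
Conditions: Bu3SnH (3.5 equiv), AIBN (cat.), toluene, 110 °C
Reagents that add atoms: none
Why: In a radical chain hydrodechlorination and desulfurisation with tin hydride, the two α-carbonyl C–Cl bonds and the C–S bond of the O,S-acetal each give stabilised radicals that abstract hydrogen, while C4 takes no part and keeps its configuration (descriptor S only through changed priorities).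

Step 7
Reactants: 15 (4S)-4-{[4-(tert-butyldimethylsilyloxy)-3-methoxyphenyl]methyl}oxolan-2-one
Product: 18 diphenyl [(3S,4R)-4-{[4-(tert-butyldimethylsilyloxy)-3-methoxyphenyl]methyl}-2-oxooxolan-3-yl]phosphonate, via lithium enolate 16 (not isolated), via phosphonite 17 (not isolated)
Conditions: LiN(iPr)2, THF, −78 °C; ClP(OPh)2, −78 °C to rt; then 30% aq H2O2, 0 °C
Reagents that add atoms: diphenyl phosphorochloridite, ClP(Oc1ccccc1)Oc1ccccc1; hydrogen peroxide, OO
Why: C-phosphinylation of a lactone enolate with a soft trivalent phosphorus chloride followed by oxidation is a known route to α-phosphono lactones; attack anti to the C4 benzyl group should favour the trans isomer, but C3 is planarised again in step 9.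

Step 8
Reactants: 19 3,4-dihydroxy-5-methoxybenzaldehyde
Product: 20 3,4-bis(tert-butyldimethylsilyloxy)-5-methoxybenzaldehyde
Conditions: TBSCl (2.4 equiv), imidazole, DMF, rt
Reagents that add atoms: tert-butyldimethylsilyl chloride, CC(C)(C)[Si](C)(C)Cl
Why: Double silyl ether formation removes both acidic catechol protons, which would quench the phosphonate carbanion, and matches the protecting group on the other arene so that one final step frees all three phenols.

Step 9
Reactants: 18 diphenyl [(3S,4R)-4-{[4-(tert-butyldimethylsilyloxy)-3-methoxyphenyl]methyl}-2-oxooxolan-3-yl]phosphonate; 20 3,4-bis(tert-butyldimethylsilyloxy)-5-methoxybenzaldehyde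
Product: 22 (3Z,4S)-3-{[3,4-bis(tert-butyldimethylsilyloxy)-5-methoxyphenyl]methylidene}-4-{[4-(tert-butyldimethylsilyloxy)-3-methoxyphenyl]methyl}oxolan-2-one, via potassium phosphonate enolate 21 (not isolated)
Conditions: KN(SiMe3)2 (0.95 equiv), 18-crown-6, THF, −78 °C; then 20, −78 to −40 °C, dark
Reagents that add atoms: none
Why: In the Z-selective diaryl phosphonate (Ando) variant of the Horner–Wadsworth–Emmons olefination the electron-poor phenoxy groups make collapse of the kinetically formed adduct faster than its reversal, which should place the aryl ring cis to the lactone carbonyl, and the slight deficit of base at low temperature spares the γ-acidic C4–H.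

Step 10
Reactants: 22 (3Z,4S)-3-{[3,4-bis(tert-butyldimethylsilyloxy)-5-methoxyphenyl]methylidene}-4-{[4-(tert-butyldimethylsilyloxy)-3-methoxyphenyl]methyl}oxolan-2-one
Product: 23 (3Z,4S)-3-[(3,4-dihydroxy-5-methoxyphenyl)methylidene]-4-[(4-hydroxy-3-methoxyphenyl)methyl]oxolan-2-one (target)
Conditions: Et3N·3HF, THF, 0 °C to rt, argon, dark
Reagents that add atoms: none
Why: Fluoride-mediated desilylation in a slightly acidic medium frees the three phenols without forming the para-phenoxide, whose quinone-methide-type delocalisation could lower the C=C rotation barrier, and exclusion of light and air protects the Z alkene and the catechol.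

**Compound list**
1 | 4-bromo-2-methoxyphenol | COc1cc(Br)ccc1O | starting material
2 | (4-bromo-2-methoxyphenoxy)(tert-butyl)dimethylsilane | COc1cc(Br)ccc1O[Si](C)(C)C(C)(C)C | intermediate
3 | methoxyallene | COC=C=C | starting material
4 | [4-(tert-butyldimethylsilyloxy)-3-methoxyphenyl]magnesium bromide | COc1cc([Mg]Br)ccc1O[Si](C)(C)C(C)(C)C | intermediate
5 | tert-butyl[2-methoxy-4-(prop-2-yn-1-yl)phenoxy]dimethylsilane | COc1cc(CC#C)ccc1O[Si](C)(C)C(C)(C)C | intermediate
6 | (1S,2R,5S)-menthyl (R)-4-methylbenzenesulfinate | CC(C)[C@H]1CC[C@H](C)C[C@@H]1O[S@@](=O)c1ccc(C)cc1 | starting material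
7 | {3-[4-(tert-butyldimethylsilyloxy)-3-methoxyphenyl]prop-1-yn-1-yl}magnesium bromide | COc1cc(CC#C[Mg]Br)ccc1O[Si](C)(C)C(C)(C)C | intermediate
8 | alkynyl p-tolyl sulfoxide, R at sulfur | COc1cc(CC#C[S@](=O)c2ccc(C)cc2)ccc1O[Si](C)(C)C(C)(C)C | intermediate
9 | (Z)-alkenyl p-tolyl sulfoxide, S at sulfur | COc1cc(C/C=C\[S@](=O)c2ccc(C)cc2)ccc1O[Si](C)(C)C(C)(C)C | intermediate
10 | trichloroacetyl chloride | ClC(Cl)(Cl)C(Cl)=O | starting material
11 | dichloroketene | ClC(Cl)=C=O | intermediate
12 | acyloxysulfonium enolate zwitterion (O-acylated 9) | COc1cc(C/C=C\[S@+](OC([O-])=C(Cl)Cl)c2ccc(C)cc2)ccc1O[Si](C)(C)C(C)(C)C | intermediate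
13 | thionium carboxylate zwitterion (after the [3,3] shift) | COc1cc(C[C@H](C=[S+]c2ccc(C)cc2)C(Cl)(Cl)C([O-])=O)ccc1O[Si](C)(C)C(C)(C)C | intermediate
14 | (4R,5S)-3,3-dichloro-5-(p-tolylthio) lactone, benzyl and arylthio cis | COc1cc(C[C@@H]2[C@H](Sc3ccc(C)cc3)OC(=O)C2(Cl)Cl)ccc1O[Si](C)(C)C(C)(C)C | intermediate
15 | (4S)-4-{[4-(tert-butyldimethylsilyloxy)-3-methoxyphenyl]methyl}oxolan-2-one | COc1cc(C[C@@H]2COC(=O)C2)ccc1O[Si](C)(C)C(C)(C)C | intermediate
16 | lithium enolate of 15 | COc1cc(C[C@@H]2COC(O[Li])=C2)ccc1O[Si](C)(C)C(C)(C)C | intermediate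
17 | (3S,4R)-3-(diphenoxyphosphanyl) lactone, trans | COc1cc(C[C@@H]2COC(=O)[C@H]2P(Oc3ccccc3)Oc3ccccc3)ccc1O[Si](C)(C)C(C)(C)C | intermediate
18 | diphenyl (3S,4R)-lactone-3-phosphonate, trans (C3 epimer equally usable) | COc1cc(C[C@@H]2COC(=O)[C@H]2P(=O)(Oc3ccccc3)Oc3ccccc3)ccc1O[Si](C)(C)C(C)(C)C | intermediate
19 | 3,4-dihydroxy-5-methoxybenzaldehyde | O=Cc1cc(O)c(O)c(OC)c1 | starting material
20 | 3,4-bis(tert-butyldimethylsilyloxy)-5-methoxybenzaldehyde | O=Cc1cc(O[Si](C)(C)C(C)(C)C)c(O[Si](C)(C)C(C)(C)C)c(OC)c1 | intermediate
21 | potassium enolate of phosphonate 18 | COc1cc(C[C@@H]2COC(O[K])=C2P(=O)(Oc3ccccc3)Oc3ccccc3)ccc1O[Si](C)(C)C(C)(C)C | intermediate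
22 | (3Z,4S)-tris(tert-butyldimethylsilyl) ether of the target | COc1cc(C[C@@H]2COC(=O)/C2=C\c2cc(O[Si](C)(C)C(C)(C)C)c(O[Si](C)(C)C(C)(C)C)c(OC)c2)ccc1O[Si](C)(C)C(C)(C)C | intermediate
23 | (3Z,4S)-3-[(3,4-dihydroxy-5-methoxyphenyl)methylidene]-4-[(4-hydroxy-3-methoxyphenyl)methyl]oxolan-2-one | COc1cc(C[C@@H]2COC(=O)/C2=C\c2cc(O)c(O)c(OC)c2)ccc1O | target

**Step count**
Total step count: 10
Longest linear sequence: 9 (steps 1 to 7, 9 and 10)

**Steps most likely to fail**

Step 5.
- What may go wrong: leakage through the rotamer that places p-tolyl inside (loss of sulfur-to-carbon chirality transfer), reductive deoxygenation of the sulfoxide by zinc, or Pummerer-type fragmentation of 12 before the sigmatropic shift.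
- Fallback: a chiral-pool bis-electrophile replaces the sulfoxide. It sets out from 4 and comes back at 18.
- CuI-catalysed opening of (S)-epichlorohydrin by 4 at the unsubstituted epoxide carbon should give (2S)-1-[4-(tert-butyldimethylsilyloxy)-3-methoxyphenyl]-3-chloropropan-2-ol F1.
- 4-Nitrobenzenesulfonyl chloride, Et3N and DMAP convert it into the (2S)-4-nitrobenzenesulfonate F2.
- The disodium dianion of (diphenoxyphosphoryl)acetic acid (NaH, THF/DMF, 0 °C) then attacks F2 through carbon at the secondary sulfonate with inversion (C3–C4). On warming with NaI the carboxylate displaces the primary chloride (5-exo-tet, C5–O1).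
- The same two ring bonds thus again arise in one flask, and steps 2 to 7 are bypassed.
- This shorter line is held in reserve because aryl participation and E2 elimination at the secondary sulfonate threaten its configurational integrity.

Step 9.
- What may go wrong: erosion of kinetic control through reversible addition and drift towards the E alkene, or sluggish addition of the hindered carbanion to the electron-rich aldehyde.
- Fallback: the geometry is fixed by chelation and carried over by a stereoretentive coupling. It sets out from 15 and comes back at 22.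
- Formylation (LiN(iPr)2, HCO2Et, THF, −78 °C) should give the (4S)-3-(hydroxymethylidene) lactone F3.
- O-Sulfonylation of its lithium chelate (TsCl, N-methylimidazole, LiOH) should give the (Z)-enol 4-methylbenzenesulfonate F4, with the sulfonyloxy group cis to C=O.
- For the partner, 3-methoxybenzene-1,2-diol is silylated (TBSCl, imidazole) to 1,2-bis(tert-butyldimethylsilyloxy)-3-methoxybenzene F5.
- F5 is borylated at its only C–H position without an ortho substituent ([Ir(OMe)(cod)]2, dtbpy, B2pin2) to the aryl pinacol boronate F6.
- Suzuki–Miyaura coupling of F4 with F6 (Pd(OAc)2, SPhos, K3PO4, toluene/H2O, 50 °C) proceeds with retention of alkene geometry and gives 22.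

Step 7.
- What may go wrong: attack of the enolate through oxygen, proton transfer from the more acidic product to unreacted enolate, or displacement of phenoxide at phosphorus.
- Fallback: an intramolecular O-to-C phosphoryl migration replaces the intermolecular C–P bond formation. It sets out from 15 and comes back at 18.
- The enolate of 15 is phosphorylated on oxygen with ClP(O)(OPh)2 to the ketene acetal phosphate F7.
- A second equivalent of LiN(iPr)2 at −78 °C metalates C3 and triggers the 1,3-phosphorus shift (vinyl phosphate to phosphonate rearrangement, known for lactone enolates with dialkyl phosphates). This delivers 18 after protonation.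

**Further compounds**
F1 | step 5 | (2S)-1-[4-(tert-butyldimethylsilyloxy)-3-methoxyphenyl]-3-chloropropan-2-ol | COc1cc(C[C@H](O)CCl)ccc1O[Si](C)(C)C(C)(C)C
F2 | step 5 | (2S)-1-[4-(tert-butyldimethylsilyloxy)-3-methoxyphenyl]-3-chloropropan-2-yl 4-nitrobenzenesulfonate | COc1cc(C[C@H](OS(=O)(=O)c2ccc([N+](=O)[O-])cc2)CCl)ccc1O[Si](C)(C)C(C)(C)C
F3 | step 9 | (4S)-4-{[4-(tert-butyldimethylsilyloxy)-3-methoxyphenyl]methyl}-3-(hydroxymethylidene)oxolan-2-one (enol of the 3-formyl lactone) | COc1cc(C[C@@H]2COC(=O)C2=CO)ccc1O[Si](C)(C)C(C)(C)C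
F4 | step 9 | (Z)-[(4S)-4-{[4-(tert-butyldimethylsilyloxy)-3-methoxyphenyl]methyl}-2-oxooxolan-3-ylidene]methyl 4-methylbenzenesulfonate | COc1cc(C[C@@H]2COC(=O)/C2=C\OS(=O)(=O)c2ccc(C)cc2)ccc1O[Si](C)(C)C(C)(C)C
F5 | step 9 | 1,2-bis(tert-butyldimethylsilyloxy)-3-methoxybenzene | COc1cccc(O[Si](C)(C)C(C)(C)C)c1O[Si](C)(C)C(C)(C)C
F6 | step 9 | 2-[3,4-bis(tert-butyldimethylsilyloxy)-5-methoxyphenyl]-4,4,5,5-tetramethyl-1,3,2-dioxaborolane | COc1cc(B2OC(C)(C)C(C)(C)O2)cc(O[Si](C)(C)C(C)(C)C)c1O[Si](C)(C)C(C)(C)C
F7 | step 7 | (3S)-3-{[4-(tert-butyldimethylsilyloxy)-3-methoxyphenyl]methyl}-2,3-dihydrofuran-5-yl diphenyl phosphate | COc1cc(C[C@@H]2COC(OP(=O)(Oc3ccccc3)Oc3ccccc3)=C2)ccc1O[Si](C)(C)C(C)(C)C
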